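12.0% of the substrate gone after 20.0 min at 13 °C is the number we would build on, so here is our quick reply to your hunch on these flasks.

the same everywhere: substrate 0.050 M; free catalyst 0.25 mM

| run | partner | temperature | remark | time |
|---|---|---|---|---|
| teal | 0.037 M | −20 °C | run made earlier |  |
| red | 0.083 M | 13 °C | run made earlier |  |
| ash | 0.0550 M | −5 °C |  | 1.5 h |
| elm | 0.0550 M |  | at −35 °C until 1.0 h, from then on at 25 °C | 1.5 h |
| larch | 0.0550 M | 25 °C |  | 1.5 h |
| maple | 0.0550 M | −35 °C |  | 1.5 h |

| run | time / min | target / % | substrate / % |
|---|---|---|---|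
| teal | 30.0 | 1.4 | 97.7 |
| teal | 50.0 | 0.1 | 98.5 |
| teal | 80.0 | 1.2 | 96.3 |
| teal | 120 | 2.2 | 97.8 |
| red | 1.50 | 2.4 | 98.1 |
| red | 4.00 | 1.6 | 96.9 |
| red | 10.0 | 5.3 | 93.8 |
| red | 20.0 | 12.4 | 88.0 |

(standard deviation of a reading: 1 percentage point)

- the flask with the highest amount of target, in percent of the substrate charged ("all alike" if they lie within 1.5 percentage points) (ash / elm / larch / maple / all alike)
- final target, as a percentage of the substrate charged, in ash
- final target, as a percentage of the substrate charged, in elm
- final target, as a percentage of the substrate charged, in larch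
- final target, as a percentage of the substrate charged, in maple



We work in fractions of the charge. Target and lost substrate go together in both runs: 2.2% against 2.20% at the last teal reading, 12.4% against 12.0% at the last red one. So we replace each curve by its mean loss constant k, a pseudo-first-order constant: the share of the remaining substrate lost per minute, with fraction left = exp(−k·t).

teal: k = −ln(left)/t = 1.85 × 10⁻⁴ min⁻¹
red: k = −ln(left)/t = 0.00639 min⁻¹

The red reading at 10.0 min gives 0.00640 min⁻¹, so these two red readings agree. The teal constant rests on a small loss read with a scatter of 1 percentage point.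

Partner and temperature moved together, and these runs cannot part them. We guess that partner has no effect, which differs from your guess. The two constants then give an activation energy of 64.6 kJ mol⁻¹. What we carry is the warm mean loss constant, k at 25 °C: 0.0191 min⁻¹. At −35 °C the same sum gives 2.68 × 10⁻⁵ min⁻¹. Reading loss as target:

larch: 82.0%
elm, cold then warm: 43.7%
ash: 8.87%
maple: 0.241%

A straight line at k would put elm's warm part at 57.2%, and the curve gives less, so we keep the exponential. Larch comes out highest.

Your forecast also says larch, with 9% in ash, 23% in elm, 47% in larch and 0.6% in maple. Its ground: “I assume first order in partner, which the data cannot confirm because partner and temperature changed together”. In larch and in elm we stand higher than the forecast.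

The flasks give 10.0% of target in ash, 34.0% in elm, 60.2% in larch and 0.271% in maple, so larch leads.

    partner + catalyst intermediate A ⇌ catalyst intermediate B (K = 26.0 L mol⁻¹, k = 363 L mol⁻¹ min⁻¹, Ea = 42.0 kJ mol⁻¹, ΔH = −27.0 kJ mol⁻¹)
    catalyst intermediate C → free catalyst + target (k = 17.9 min⁻¹, Ea = 66.0 kJ mol⁻¹)
    substrate + by-product → side product (k = 0.989 L mol⁻¹ min⁻¹, Ea = 66.0 kJ mol⁻¹)
    substrate + free catalyst ⇌ catalyst intermediate A (K = 1600 L mol⁻¹, k = 85.0 L mol⁻¹ min⁻¹, Ea = 54.0 kJ mol⁻¹, ΔH = −21.0 kJ mol⁻¹)
    catalyst intermediate B → by-product + catalyst intermediate C (k = 130 min⁻¹, Ea = 61.0 kJ mol⁻¹)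
    (constants at 25 °C)

Unbound substrate in elm is down by 47.5% against our 43.7%, and nearly all of that stands as 34.0% target and 13.4% side product. Take the flask like elm with 6.3 × 10⁻⁴ M of free catalyst and scale k by the catalyst charge, a factor of 2.52. The reckoning leaves 23.6% of the substrate. That flask holds 19% unbound substrate, 18.5% side product and 62.3% target.

(The data were computed from invented constants; noise was put on by code.)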